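Sunday's flask held 19.7 times the reagent of Thursday's, and after 10.0 d its mono adduct read 4.5% against Thursday's 30.5%. So I compared two amounts per starting material charged: the reagent offered, E, and the reagent taken up, n, the turnover count or degree of substitution.

common to all: starting material 0.020 M

| run | reagent | remark | time |
|---|---|---|---|
| Thursday's | 0.029 M | run made earlier |  |
| Sunday's | 0.57 M | run made earlier |  |
| north-west | 0.0200 M |  | 10 d |
| north | 0.0400 M |  | 10 d |
| south | 0.0800 M |  | 10 d |
| north-east | 0.200 M |  | 10 d |
| east | 0.400 M |  | 10 d |

| run | time / d | mono adduct / % | starting material / % |
|---|---|---|---|
| Thursday's | 2.50 | 32.8 | 20.4 |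
| Thursday's | 5.00 | 32.1 | 15.6 |
| Thursday's | 8.00 | 30.5 | 12.5 |
| Thursday's | 10.0 | 30.5 | 11.2 |
| Sunday's | 1.25 | 14.2 | 0.4 |
| Sunday's | 4.00 | 8.0 | 0.2 |
| Sunday's | 6.00 | 6.3 | 0.1 |
| Sunday's | 10.0 | 4.5 | 0.2 |

(readings scatter by 0.5 percentage points)

- amount of mono adduct at the end, in percent of the starting material charged for north-west, north, south, north-east, east, in this order
- the course of these numbers from the first flask to the last (hardly changes / falls, then rises / falls all the way / rises, then falls / rises all the way)

- "hardly changes" means that all values lie within two and a half points (for a concentration: within two and a half percent of the largest)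

I assumed that mono adduct had taken one reagent and that every other reacted starting material had taken one or two. On that count Thursday's final readings put n between 0.888 and a ceiling of 1.47, against E = 1.45, so I estimated that at least 0.612 of the offer was taken up. On the same count Sunday's readings gave n no higher than 1.95 against E = 28.5, a share of 6.84% at most. Offering more had therefore not bought turnovers in proportion.

I took mono adduct to be made by the first turnover and lost to the second, so it should stand highest near n of one. North-west, offered 1.00 equivalent, should stop between 0.612 and one, so I set it below Thursday's reading. North, offered 2.00, should lie close to Thursday's reading, and the later flasks should fall towards Sunday's without reaching it. My row therefore rose, then fell. The forecast gave 37%, 20%, 8%, 5.3% and 4.7%, a course that falls all the way, reading the runs as “redistribution equilibrium rather than a simple consecutive sequence”, and so it parted from mine.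

The flasks gave 25.2%, 29.8%, 21.0%, 10.9% and 6.81%: the row rises, then falls.

    starting material + reagent → mono adduct + released group (k = 1.80 M⁻¹ h⁻¹)
    starting material + reagent → other mono adduct + released group (k = 1.30 M⁻¹ h⁻¹)
    reagent + mono adduct → double product + released group (k = 0.820 M⁻¹ h⁻¹)
    reagent + other mono adduct → double product + released group (k = 0.270 M⁻¹ h⁻¹)
    2 reagent → self-condensation product (k = 0.750 M⁻¹ h⁻¹)
    starting material + mono adduct → side product (k = 0.210 M⁻¹ h⁻¹)

Released group leaves once per reagent taken up by starting material or an adduct, so it counts n directly. North stood at 1.16, under Thursday's ceiling of 1.47, and held the top of the row. East, offered 20.0 equivalents, reached 1.72, under Sunday's ceiling of 1.95, and that second turnover took its mono adduct: without reagent + mono adduct → double product + released group, east holds 57.6% instead of 6.81%.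

The data are calculated with made-up constants; noise was put on by code.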